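The target is counted as a fraction of the starting material charged, so before any rate I ask what part of that charge goes elsewhere.

| flask | starting material | reagent | protic impurity | remark | time |
|---|---|---|---|---|---|
| autumn | 0.091 M | 0.65 M (in portions, 2) | 0.025 M | run made earlier; portions every 50 h |  |
| dawn | 0.22 M | 0.65 M (in portions, 2) | 0.025 M | run made earlier; portions every 50 h |  |
| midnight | 0.55 M | 0.65 M (in portions, 2) | 0.025 M | run made earlier; portions every 50 h |  |
| Monday's | 0.10 M | 0.650 M (in portions, 2) | 0.0250 M | the portions of reagent follow each other after 50 h, the first at the start | 20 d |
| Wednesday's | 0.15 M | 0.650 M (in portions, 2) | 0.0250 M | the portions of reagent follow each other after 50 h, the first at the start | 20 d |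
| Sunday's | 0.20 M | 0.650 M (in portions, 2) | 0.0250 M | the portions of reagent follow each other after 50 h, the first at the start | 20 d |
| Tuesday's | 0.30 M | 0.650 M (in portions, 2) | 0.0250 M | the portions of reagent follow each other after 50 h, the first at the start | 20 d |
| Saturday's | 0.50 M | 0.650 M (in portions, 2) | 0.0250 M | the portions of reagent follow each other after 50 h, the first at the start | 20 d |

- autumn (time / d: target / %): 2.08: 5.6; 4.00: 19.2; 6.00: 26.8; 8.00: 29.4; 10.0: 31.5
- dawn (time / d: target / %): 0.833: 1.1; 1.67: 4.0; 3.00: 11.0; 5.00: 22.7; 10.0: 33.6
- midnight (time / d: target / %): 2.08: 2.3; 4.00: 10.8; 6.00: 15.4; 8.00: 17.7; 10.0: 20.3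

(standard deviation of a reading: 0.3 percentage points)

- what was read earlier has a scatter of 0.3 percentage points, one standard deviation
- "hardly changes" means that all values lie within two and a half points (for a concentration: within two and a half percent of the largest)

- amount of target at the end, in percent of the starting material charged for Monday's, Wednesday's, Sunday's, Tuesday's, Saturday's, in this order
- the course of these numbers from the first flask to the last (hardly changes / falls all the way / rises, then falls / rises all the way / falls, then rises)

I assume that the protic impurity takes starting material one for one. Its charge is smaller than that of the starting material in each flask, so I treat it as the limiting reagent of that loss and reckon its fraction of the charge: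

s = impurity charge / starting material charge: Monday's 0.250, Saturday's 0.0500

This impurity share is what I carry. By hand, turning the starting material up lowers s and so opens more of the charge to the target. To see what else that setting does, I divide each last reading, taken at 10.0 d, by what s leaves, and call the result the clean yield w:

w = target / (1 − s): autumn 0.434, dawn 0.379, midnight 0.213

The reagent charge stays put, so reagent per starting material falls from 7.14 in autumn through 2.95 at dawn to 1.18 at midnight, and w falls with it. I read this as control passing from the impurity to the reagent somewhere between dawn and midnight. I keep the spacing of 50 h that the earlier runs had, so my reckoning says nothing about it. I also leave out the later days, although autumn still gained 2.1 percentage points over its last two days. Taking w from the nearest run, my own reckoning is: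

Monday's 0.326, Tuesday's 0.347, Saturday's 0.202

The forecast gives 40 %, 43 %, 42 %, 39 % and 30 %, a course that rises, then falls, from the reading that "A smooth curve through these points against log concentration peaks near 0.16 M".

The flasks give 32.9 %, 35.2 %, 36.7 %, 37.8 % and 28.6 %, a course that rises, then falls, by these steps:

    starting material + protic impurity → quenched substrate (k = 1.75 × 10⁻⁴ /M/s)
    starting material + reagent → intermediate A (k = 1.37 × 10⁻⁵ /M/s)
    intermediate A ⇌ intermediate C (K = 1.20, k = 4.09 × 10⁻⁷ /s)
    reagent ⇌ dormant form (K = 0.200, k = 1.95 × 10⁻⁴ /s)
    reagent + intermediate B → target (k = 1.10 × 10⁻⁵ /M/s)
    starting material + reagent → intermediate B (k = 9.93 × 10⁻⁶ /M/s)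

The row turns at 0.30 M, in Tuesday's flask. Monday's s of 25.0 % stands beside 21.6 % of quenched substrate, and its clean yield comes to 0.439, while Tuesday's comes to 0.412. Saturday's s of 5.00 % stands beside 5.00 % of quenched substrate, and its clean yield is 0.301, above the 0.213 I took from midnight, with 5.26 % of the reagent's charge left at 20.0 d.

The numbers in the tables were generated by integration from invented constants; noise was put on by code.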